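# Uprolide D: radical-macrocyclization route

**Assumptions (one line each)**
- (S)-4-Methyltetrahydropyran-2-one (β-methyl-δ-valerolactone) is taken as commercially available.
- Tartrate and Shi-catalyst enantiomers are chosen to give the epoxide configurations drawn.
- The C14 epimer formed in Step 12 is separable by chromatography.

**Retrosynthesis**
- Uprolide D comes from a late Pd cyclocarbonylation of a C7–OH/C8-alkyne. The alkyne is made by syn-selective alkynylalane opening of a trans-7,8-epoxide.
- The C11–O–C14 oxa-bridge and C10–OH come from transannular 5-exo opening of a (10R,11R) trisubstituted epoxide by C14–OH.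
- The 14-membered ring, the C14 carbinol and the exocyclic methylene form in one SmI₂ ketyl–alkyne macrocyclization (C14–C1) of a TMS-alkynyl aldehyde.
- The precursor is built by E-selective cross-metathesis of a lactone-derived C1–C7 piece and a 4-pentyn-1-ol-derived C8–C14 piece, followed by Sharpless epoxidation.
- Order of ring formation: 14-membered carbocycle (radical), then THF bridge, then γ-lactone.

---

### Step 1
**Reactants:** 1, (S)-4-methyltetrahydro-2H-pyran-2-one
**Product:** 2, (3R,4S)-3-hydroxy-4-methyltetrahydro-2H-pyran-2-one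
**Conditions:** LiHMDS, THF, –78 °C; then Davis oxaziridine, –78 °C
**Reagents that add atoms:** Davis oxaziridine (transfers O), O=S(=O)(c1ccccc1)N1OC1c1ccccc1
**Why:** Enolate hydroxylation (Davis oxidation) occurs anti to the β-methyl group, giving the trans lactone. This sets C6 (R) syn to C5 (S) in the open-chain sense.

### Step 2
**Reactants:** 2
**Product:** 3, (3R,4S)-3-(tert-butyldimethylsilyloxy)-4-methyltetrahydropyran-2-one
**Conditions:** TBSCl, imidazole, DMF, rt
**Reagents that add atoms:** TBSCl, CC(C)(C)[Si](C)(C)Cl
**Why:** Silylation masks C6–OH. A free 1,4-hydroxy iodide would otherwise cyclize to a THF in Steps 5–6.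

### Step 3
**Reactants:** 3
**Product:** 4, lactol (anomeric mixture)
**Conditions:** DIBAL-H (1.05 equiv), toluene, –78 °C
**Reagents that add atoms:** none
**Why:** Partial reduction stops at the lactol stage. The lactol masks the C7 aldehyde and keeps C6 from epimerizing.

### Step 4
**Reactants:** 4
**Product:** 5, (3S,4S)-4-(TBSO)-3-methylhex-5-en-1-ol
**Conditions:** Ph₃P=CH₂ (3 equiv; from Ph₃PCH₃Br/KOtBu), THF, 0 °C → rt
**Reagents that add atoms:** methylenetriphenylphosphorane (leaves CH₂), C=P(c1ccccc1)(c1ccccc1)c1ccccc1
**Why:** Wittig methylenation of the ring-opened aldehyde form gives the terminal alkene and frees the C3 primary alcohol. No new stereocenter is formed. The α-silyloxy centre is protected by the low temperature and the short lifetime of the free aldehyde.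

### Step 5
**Reactants:** 5
**Product:** 6, tert-butyl{[(3S,4S)-6-iodo-4-methylhex-1-en-3-yl]oxy}dimethylsilane
**Conditions:** I₂, PPh₃, imidazole, Et₂O/MeCN, 0 °C
**Reagents that add atoms:** iodine, II
**Why:** Appel iodination of the primary alcohol proceeds with no stereochemical change.

### Step 6
**Reactants:** 6; 7, 1-(trimethylsilyl)propyne
**Product:** 8, (3S,4S)-TBS-protected 4-methyl-9-TMS-non-1-en-8-yn-3-ol (C1–C7 piece, with a TMS-alkyne)
**Conditions:** 7 + n-BuLi, THF, –78 → 0 °C; then 6, HMPA, –78 °C → rt
**Reagents that add atoms:** none (the CH₂C≡C–TMS unit comes from 7)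
**Why:** SN2 alkylation of the propargyllithium forms the C2–C3 bond and installs the TMS-capped alkyne required to direct exo attack in Step 12.

### Step 7
**Reactants:** 9, 4-pentyn-1-ol
**Product:** 10, (E)-4-methylocta-4,7-dien-1-ol
**Conditions:** Me₃Al, Cp₂ZrCl₂ (cat.), ClCH₂CH₂Cl, rt; then CuCl (cat.), allyl bromide, 0 °C → rt
**Reagents that add atoms:** trimethylaluminum, C[Al](C)C; allyl bromide, C=CCBr
**Why:** Negishi carboalumination is a syn addition and gives the E-trisubstituted vinylalane. Cu-catalysed allylation proceeds with retention of alkene geometry.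

### Step 8
**Reactants:** 8; 10 (3 equiv)
**Product:** 11, (4E,7E,9R,10S)-9-(TBSO)-4,10-dimethyl-15-TMS-pentadeca-4,7-dien-14-yn-1-ol
**Conditions:** Hoveyda–Grubbs II (5 mol %), CH₂Cl₂, 40 °C
**Reagents that add atoms:** none (ethylene is lost)
**Why:** Cross-metathesis of the two terminal alkenes joins C7 and C8 and gives the E-alkene selectively. The trisubstituted alkene does not react. The C8 excess of 10 suppresses dimer formation.

### Step 9
**Reactants:** 11
**Product:** 12, (4E,7E,9R,10S)-4,10-dimethyl-15-TMS-pentadeca-4,7-dien-14-yne-1,9-diol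
**Conditions:** HF·pyridine, THF/pyridine, 0 °C → rt
**Reagents that add atoms:** none
**Why:** Acidic fluoride removes the secondary TBS ether but leaves the C(sp)–TMS bond intact. (TBAF would cleave the alkynyl TMS.) This unmasks the allylic alcohol needed for directed epoxidation.

### Step 10
**Reactants:** 12
**Product:** 13, trans-(7S,8S)-epoxy alcohol
**Conditions:** Ti(OiPr)₄, L-(+)-DIPT, TBHP, 4 Å MS, CH₂Cl₂, –20 °C
**Reagents that add atoms:** tert-butyl hydroperoxide (transfers O), CC(C)(C)OO
**Why:** Sharpless asymmetric epoxidation is directed by the C9 allylic alcohol and is chemoselective over the remote trisubstituted alkene. L-(+)-DIPT delivers O to the face giving (7S,8S). With the (9R) carbinol this is the matched threo pair. It fixes C7/C8, and the trans epoxide later gives the syn relationship needed for the cis-fused lactone.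

### Step 11
**Reactants:** 13
**Product:** 14, C14 aldehyde
**Conditions:** TEMPO (cat.), KBr, NaOCl, NaHCO₃, CH₂Cl₂/H₂O, 0 °C
**Reagents that add atoms:** none
**Why:** Anelli oxidation is selective for the primary alcohol over the secondary C6–OH. The buffer protects the epoxide, and no stereocenter is involved.

### Step 12
**Reactants:** 14
**Product:** 15, 14-membered carbocycle (C14–OH, C1=C18H–TMS, C10=C11 E, trans-7,8-epoxide); C14 epimer also formed and separated
**Conditions:** SmI₂ (3 equiv), HMPA, t-BuOH, THF, rt; substrate added by syringe pump to ~2 mM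
**Reagents that add atoms:** none (H from t-BuOH)
**Why:** Proposed new method: the aldehyde is reduced to a Sm(III) ketyl. This nucleophilic radical adds 14-exo to C1 of the TMS-alkyne, because attack β to silicon gives a stabilized α-silyl vinyl radical. The vinyl radical is then reduced and protonated. The closest known reaction type is SmI₂ ketyl–alkyne 5/6-exo-dig cyclization (Molander/Reissig), extended here to a macrocycle. The step forms the C14–C1 bond, the C14 carbinol and the exocyclic alkene together. The C14 configuration is set by the macrocyclic conformation and is later checked by the bridging THF closure.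

### Step 13
**Reactants:** 15
**Product:** 16, (10R,11R)-epoxide macrocycle
**Conditions:** Shi fructose-derived ketone (30 mol %), Oxone, K₂CO₃, Na₂EDTA, MeCN/DMM/aq. buffer, 0 °C (pH 10.5)
**Reagents that add atoms:** potassium peroxymonosulfate (transfers O), [K+].OOS(=O)(=O)[O-]
**Why:** Shi epoxidation selects the trisubstituted E-alkene over the vinylsilane. Catalyst control sets C10/C11 as (10R,11R), trans from the E-alkene.

### Step 14
**Reactants:** 16
**Product:** 17, oxa-bridged macrocycle (THF, C10–OH, C11 quaternary)
**Conditions:** CSA (0.1 equiv), CH₂Cl₂, 0 °C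
**Reagents that add atoms:** none
**Why:** Acid-catalysed transannular 5-exo opening of the epoxide by C14–OH occurs at the tertiary carbon C11 with inversion. The 11R epoxide carbon becomes 11S and C10–OH is released with retention. This gives the cis-2,5-bridged THF and establishes the C10/C11 anti relationship. The C14 configuration that bridges is the one carried forward.

### Step 15
**Reactants:** 17
**Product:** 18, homopropargylic diol (C8–C≡C–TMS, C7–OH)
**Conditions:** Et₂AlC≡C–TMS (5 equiv; TMS-acetylene + n-BuLi, then Et₂AlCl), toluene/hexane, –78 °C → rt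
**Reagents that add atoms:** trimethylsilylacetylene, C[Si](C)(C)C#C
**Why:** Yamaguchi–Hirao alkynylalane opening of a 2,3-epoxy alcohol occurs at the distal carbon C8 with inversion. Applied to the trans epoxide, this gives the C7/C8 syn relationship (O7 and C9 syn), which becomes the cis-fused lactone.

### Step 16
**Reactants:** 18
**Product:** 19, terminal alkyne (the vinylsilane is retained)
**Conditions:** K₂CO₃, MeOH, rt
**Reagents that add atoms:** none
**Why:** Base-mediated protodesilylation cleaves the alkynyl C–Si bond only. The vinylsilane is inert.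

### Step 17
**Reactants:** 19
**Product:** 20, α-methylene-γ-lactone (vinylsilane still present)
**Conditions:** Pd(OAc)₂ (5 mol %), thiourea ligand, TsOH (cat.), CO (1 atm), THF, 50 °C
**Reagents that add atoms:** carbon monoxide, [C-]#[O+]
**Why:** Norton Pd-catalysed cyclocarbonylation of a homopropargylic alcohol gives the α-methylene-γ-butyrolactone (5-exo). C7 and C8 stereochemistry is retained, giving the cis-fused lactone.

### Step 18
**Reactants:** 20
**Product:** 21, Uprolide D
**Conditions:** TFA (5% v/v), CH₂Cl₂, 0 °C
**Reagents that add atoms:** none (H from TFA)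
**Why:** Protonation at C18 gives the tertiary cation at C1, which is stabilized by the β-silyl group. Loss of TMS then gives the exocyclic methylene (protodesilylation).

---

### Compound list
| # | Name | SMILES | Role |
|---|---|---|---|
| 1 | (S)-4-methyltetrahydropyran-2-one | C[C@H]1CCOC(=O)C1 | starting material |
| 2 | (3R,4S)-3-hydroxy-4-methyl-δ-lactone | O=C1OCC[C@H](C)[C@H]1O | intermediate |
| 3 | TBS ether of 2 | O=C1OCC[C@H](C)[C@H]1O[Si](C)(C)C(C)(C)C | intermediate |
| 4 | lactol of 3 | OC1OCC[C@H](C)[C@H]1O[Si](C)(C)C(C)(C)C | intermediate |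
| 5 | (3S,4S)-4-TBSO-3-methylhex-5-en-1-ol | OCC[C@H](C)[C@@H](O[Si](C)(C)C(C)(C)C)C=C | intermediate |
| 6 | primary iodide | ICC[C@H](C)[C@@H](O[Si](C)(C)C(C)(C)C)C=C | intermediate |
| 7 | 1-(trimethylsilyl)propyne | C[Si](C)(C)C#CC | starting material |
| 8 | TMS-alkyne/vinyl C1–C7 piece | C[Si](C)(C)C#CCCC[C@H](C)[C@@H](O[Si](C)(C)C(C)(C)C)C=C | intermediate |
| 9 | 4-pentyn-1-ol | C#CCCCO | starting material |
| 10 | (E)-4-methylocta-4,7-dien-1-ol | OCCC/C(C)=C/CC=C | intermediate |
| 11 | cross-metathesis product | C[Si](C)(C)C#CCCC[C@H](C)[C@@H](O[Si](C)(C)C(C)(C)C)/C=C/C/C=C(\C)CCCO | intermediate |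
| 12 | allylic alcohol diol | C[Si](C)(C)C#CCCC[C@H](C)[C@@H](O)/C=C/C/C=C(\C)CCCO | intermediate |
| 13 | trans-(7S,8S) epoxy alcohol | C[Si](C)(C)C#CCCC[C@H](C)[C@@H](O)[C@@H]1O[C@H]1C/C=C(\C)CCCO | intermediate |
| 14 | C14 aldehyde | C[Si](C)(C)C#CCCC[C@H](C)[C@@H](O)[C@@H]1O[C@H]1C/C=C(\C)CCC=O | intermediate |
| 15 | macrocyclic alkene/epoxide (C14–OH) | O[C@@H]1CC/C(C)=C/C[C@@H]2O[C@H]2[C@H](O)[C@@H](C)CCCC1=C[Si](C)(C)C | intermediate |
| 16 | (10R,11R)-epoxide macrocycle | O[C@@H]1CC[C@@]2(C)O[C@@H]2C[C@@H]2O[C@H]2[C@H](O)[C@@H](C)CCCC1=C[Si](C)(C)C | intermediate |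
| 17 | oxa-bridged macrocycle | C[Si](C)(C)C=C1CCC[C@H](C)[C@@H](O)[C@@H]2O[C@H]2C[C@@H](O)[C@]2(C)CC[C@H]1O2 | intermediate |
| 18 | C8 TMS-alkyne diol | C[Si](C)(C)C=C1CCC[C@H](C)[C@@H](O)[C@H](O)[C@H](C#C[Si](C)(C)C)C[C@@H](O)[C@]2(C)CC[C@H]1O2 | intermediate |
| 19 | terminal alkyne | C[Si](C)(C)C=C1CCC[C@H](C)[C@@H](O)[C@H](O)[C@H](C#C)C[C@@H](O)[C@]2(C)CC[C@H]1O2 | intermediate |
| 20 | lactone vinylsilane | C[Si](C)(C)C=C1CCC[C@H](C)[C@@H](O)[C@@H]2OC(=O)C(=C)[C@@H]2C[C@@H](O)[C@]2(C)CC[C@H]1O2 | intermediate |
| 21 | Uprolide D | C=C1CCC[C@H](C)[C@@H](O)[C@@H]2OC(=O)C(=C)[C@@H]2C[C@@H](O)[C@]2(C)CC[C@H]1O2 | target |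

**Total steps:** 18.
**Longest linear sequence:** 17 steps (1→2→3→4→5→6→8→11→12→13→14→15→16→17→18→19→20→21, counting step 7 as a parallel branch).

### Three steps most likely to fail
1. **Step 12 (SmI₂ macrocyclization).** Risks are endo (15-membered) attack, aldehyde pinacol dimerization and the wrong C14 epimer.
   *Fallback:* change the ring-closing reaction to an intramolecular Nozaki–Hiyama–Kishi (NHK) vinylation. In Step 6, alkylate the C3 organozinc from 6 (OH protected) with 2,3-dibromopropene to give the C1 vinyl bromide, then close the ring by Cr/Ni-mediated addition to the C14 aldehyde.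
2. **Steps 13–14 (facial selectivity of the Shi epoxidation on the macrocycle and THF closure).** The ring conformation may override catalyst control, or the wrong C14 epimer may not bridge.
   *Fallback:* epimerize any wrong C14 isomer by oxidation to the enone and Luche reduction.
3. **Step 17 (Pd cyclocarbonylation with free C6/C10 hydroxyls).** A competing δ-lactone (C6–OH) or catalyst poisoning could occur.
   *Fallback:* change the lactone construction. Open the 7,8-epoxide instead with a 2-(silyloxymethyl)vinyl cuprate from 2-bromoallyl alcohol. Then form the lactone by TEMPO/PhI(OAc)₂ oxidative lactonization of the resulting 1,4-diol, replacing Steps 15–17.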